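**Retrosynthetic overview**
1. Opening the ring B hemiketal leads back to an achiral 1-aryl-4-(pyron-6-yl)butane-1,3-dione. C2 is configurationally labile, so the (R) antipode is secured in the last operation by resolution.
2. The β-diketone comes from a 1,3-diol by oxidation. The key C2–CH2(pyrone) bond comes from an intermolecular vinylogous aldol addition of lithiated 4-benzyloxy-6-methyl-2-pyrone to a 3-aryl-3-silyloxypropanal.
3. That aldehyde comes from an acetate-type aldol of the N-methoxy-N-methylacetamide enolate with 2,4-bis(benzyloxy)-6-isopentylbenzaldehyde, followed by silylation and i-Bu2AlH reduction.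
4. The benzaldehyde comes from 5-isopentylresorcinol by Vilsmeier formylation and benzylation. The resorcinol comes from 3,5-dimethoxybenzaldehyde and the isobutyl ylide by Wittig reaction, hydrogenation and BBr3.
5. Ring order: ring A (arene) and ring C (pyrone, from triacetic acid lactone) are bought in. Ring B is the only ring formed, in the penultimate step.

**Assumption:** C2 is a hemiketal carbon that can invert through the open-chain diketone, so no earlier stereocentre can be relayed to it; the (R) form is fixed last and must be kept cold, neutral and out of protic solvents, and the carbinol centres of the intermediates are carried as racemates or diastereomer mixtures because they are oxidised away.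

**Step 1**
Reactants: 1 3,5-dimethoxybenzaldehyde; 2 (2-methylpropyl)triphenylphosphonium bromide
Product: 4 1,3-dimethoxy-5-(3-methylbut-1-en-1-yl)benzene (Z/E mixture), via phosphorus ylide 3 (not isolated)
Conditions: KOt-Bu (1.2 equiv), THF, 0 °C, 30 min; then 1, 0 °C → rt
Reagents that add atoms: none
Why: This is a Wittig olefination of a non-enolisable aromatic aldehyde with a non-stabilised ylide, and the alkene geometry does not matter because the double bond is saturated next.

**Step 2**
Reactants: 4 1,3-dimethoxy-5-(3-methylbut-1-en-1-yl)benzene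
Product: 5 1,3-dimethoxy-5-(3-methylbutyl)benzene
Conditions: H2 (1 atm), 10% Pd/C, EtOAc, rt
Reagents that add atoms: none
Why: Heterogeneous catalytic hydrogenation of a styrene-type alkene converges both isomers to one alkane, and the aryl methyl ethers are inert.

**Step 3**
Reactants: 5 1,3-dimethoxy-5-(3-methylbutyl)benzene
Product: 7 5-(3-methylbutyl)benzene-1,3-diol, via bis(dibromoboryl) ether 6 (not isolated)
Conditions: BBr3 (3 equiv), CH2Cl2, −78 °C → rt; then H2O, 0 °C
Reagents that add atoms: none
Why: Lewis-acid cleavage of aryl methyl ethers is the standard entry to 5-alkylresorcinols, and the molecule has no other functional group.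

**Step 4**
Reactants: 7 5-(3-methylbutyl)benzene-1,3-diol
Product: 9 2,4-dihydroxy-6-(3-methylbutyl)benzaldehyde, via aryl iminium salt 8 (not isolated)
Conditions: POCl3 (1.5 equiv), DMF, 0 °C → rt; then ice–H2O, rt
Reagents that add atoms: N,N-dimethylformamide CN(C)C=O; water O
Why: Vilsmeier–Haack formylation of 5-alkylresorcinols occurs para to one hydroxyl and ortho to the other, avoiding the crowded site between the two oxygens, which gives exactly the substitution pattern of ring A.

**Step 5**
Reactants: 9 2,4-dihydroxy-6-(3-methylbutyl)benzaldehyde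
Product: 10 2,4-bis(benzyloxy)-6-(3-methylbutyl)benzaldehyde
Conditions: BnBr (2.4 equiv), K2CO3 (3 equiv), DMF, 60 °C
Reagents that add atoms: benzyl bromide BrCc1ccccc1
Why: In this Williamson ether synthesis, warming in DMF also alkylates the hydrogen-bonded ortho phenol, and benzyl is chosen because it leaves under neutral conditions at the end.

**Step 6**
Reactants: 10 2,4-bis(benzyloxy)-6-(3-methylbutyl)benzaldehyde; 11 N-methoxy-N-methylacetamide
Product: 13 rac-3-[2,4-bis(benzyloxy)-6-(3-methylbutyl)phenyl]-3-hydroxy-N-methoxy-N-methylpropanamide, via lithium amide enolate 12 (not isolated)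
Conditions: 11 (1.35 equiv), commercial LiN(i-Pr)2 solution (1.3 equiv), THF, −78 °C, 30 min; then 10, −78 °C, 1 h; AcOH quench at −78 °C
Reagents that add atoms: none
Why: This is a directed aldol addition of a preformed lithium enolate to a non-enolisable aldehyde; the cold acidic quench prevents retro-aldol, and the new carbinol centre is racemic and is erased in step 12.

**Step 7**
Reactants: 13 rac-3-[2,4-bis(benzyloxy)-6-(3-methylbutyl)phenyl]-3-hydroxy-N-methoxy-N-methylpropanamide
Product: 14 rac-3-[2,4-bis(benzyloxy)-6-(3-methylbutyl)phenyl]-3-[(tert-butyldimethylsilyl)oxy]-N-methoxy-N-methylpropanamide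
Conditions: TBSOTf (1.3 equiv), 2,6-lutidine (2 equiv), CH2Cl2, −78 → 0 °C
Reagents that add atoms: tert-butyldimethylsilyl triflate CC(C)(C)[Si](C)(C)OS(=O)(=O)C(F)(F)F
Why: In this silyl ether protection the triflate silylates the hindered carbinol quickly, while lutidine keeps the medium non-acidic so that the electron-rich benzylic C–O bond does not ionise.

**Step 8**
Reactants: 14 rac-3-[2,4-bis(benzyloxy)-6-(3-methylbutyl)phenyl]-3-[(tert-butyldimethylsilyl)oxy]-N-methoxy-N-methylpropanamide
Product: 16 rac-3-[2,4-bis(benzyloxy)-6-(3-methylbutyl)phenyl]-3-[(tert-butyldimethylsilyl)oxy]propanal, via aluminium hemiaminal 15 (not isolated)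
Conditions: i-Bu2AlH (1.4 equiv), THF, −78 °C; then aq. KNaC4H4O6, rt
Reagents that add atoms: none
Why: In this Weinreb amide reduction the chelated tetrahedral adduct 15 survives until work-up, so the reaction stops cleanly at the aldehyde, and benzyl and silyl ethers are untouched.

**Step 9**
Reactants: 17 4-hydroxy-6-methyl-2H-pyran-2-one (triacetic acid lactone)
Product: 18 4-(benzyloxy)-6-methyl-2H-pyran-2-one
Conditions: BnBr (1.1 equiv), K2CO3 (1.5 equiv), DMF, rt
Reagents that add atoms: benzyl bromide BrCc1ccccc1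
Why: Williamson-type O-alkylation of the vinylogous acid in a polar aprotic solvent goes mainly at O4, and the minor C3-benzyl product is removed by chromatography.

**Step 10 (key fragment coupling)**
Reactants: 16 rac-3-[2,4-bis(benzyloxy)-6-(3-methylbutyl)phenyl]-3-[(tert-butyldimethylsilyl)oxy]propanal; 18 4-(benzyloxy)-6-methyl-2H-pyran-2-one
Product: 20 4-(benzyloxy)-6-{4-[2,4-bis(benzyloxy)-6-(3-methylbutyl)phenyl]-4-[(tert-butyldimethylsilyl)oxy]-2-hydroxybutyl}-2H-pyran-2-one (mixture of racemic diastereomers), via lithium pyrone dienolate 19 (not isolated)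
Conditions: 18 (1.3 equiv), commercial LiN(i-Pr)2 solution (1.25 equiv), THF, −78 °C, 45 min; then 16, −78 °C, 1.5 h; AcOH quench at −78 °C
Reagents that add atoms: none
Why: This is an intermolecular vinylogous aldol addition in which the C6-methyl group of a 4-alkoxy-2-pyrone is deprotonated to an extended dienolate that attacks aldehydes through its exocyclic carbon faster than it enolises them at −78 °C; the new carbinol forms without control, and both carbinol centres are erased in step 12.

**Step 11**
Reactants: 20 4-(benzyloxy)-6-{4-[2,4-bis(benzyloxy)-6-(3-methylbutyl)phenyl]-4-[(tert-butyldimethylsilyl)oxy]-2-hydroxybutyl}-2H-pyran-2-one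
Product: 21 4-(benzyloxy)-6-{4-[2,4-bis(benzyloxy)-6-(3-methylbutyl)phenyl]-2,4-dihydroxybutyl}-2H-pyran-2-one (mixture of racemic diastereomers)
Conditions: Bu4NF (2 equiv), AcOH (2 equiv), THF, 0 °C → rt
Reagents that add atoms: none
Why: Buffered fluoride desilylation is done while no carbonyl flanks the chain, so neither base-induced β-elimination nor acid ionisation of the benzylic carbinol can occur.

**Step 12**
Reactants: 21 4-(benzyloxy)-6-{4-[2,4-bis(benzyloxy)-6-(3-methylbutyl)phenyl]-2,4-dihydroxybutyl}-2H-pyran-2-one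
Product: 24 1-[2,4-bis(benzyloxy)-6-(3-methylbutyl)phenyl]-4-[4-(benzyloxy)-2-oxo-2H-pyran-6-yl]butane-1,3-dione, via benzylic hydroxy ketone 22 (not isolated), via aryl keto carbinol 23 (not isolated)
Conditions: IBX (5 equiv), EtOAc, 75 °C, 4–6 h; filter, concentrate
Reagents that add atoms: none
Why: IBX as a suspension in hot EtOAc takes secondary alcohols and β-hydroxy ketones to β-diketones without attacking the active methylenes, benzyl ethers or pyrone, and it removes both carbinol stereocentres to give an achiral compound.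

**Step 13**
Reactants: 24 1-[2,4-bis(benzyloxy)-6-(3-methylbutyl)phenyl]-4-[4-(benzyloxy)-2-oxo-2H-pyran-6-yl]butane-1,3-dione
Product: 26 rac-2,7-dihydroxy-2-[(4-hydroxy-2-oxo-2H-pyran-6-yl)methyl]-5-(3-methylbutyl)-2,3-dihydro-4H-chromen-4-one, via open-chain diketone 25 (not isolated)
Conditions: H2 (1 atm), 10% Pd/C, EtOAc–THF 1:1, rt, followed by HPLC-MS and stopped at 3 equiv uptake; filter, evaporate below 25 °C, no acid
Reagents that add atoms: none
Why: Neutral catalytic hydrogenolysis removes all three benzyl groups, and the only ortho phenol then adds to the C3 ketone of the chain (spontaneous hemiketalisation) to close ring B without dehydration to the chromone; C2 forms as a racemate because no chiral information is present.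

**Step 14**
Reactants: 26 rac-2,7-dihydroxy-2-[(4-hydroxy-2-oxo-2H-pyran-6-yl)methyl]-5-(3-methylbutyl)-2,3-dihydro-4H-chromen-4-one
Product: 27 (2R)-2,7-dihydroxy-2-[(4-hydroxy-2-oxo-2H-pyran-6-yl)methyl]-5-(3-methylbutyl)-2,3-dihydro-4H-chromen-4-one
Conditions: preparative SFC on an immobilised cellulose tris(3,5-dichlorophenylcarbamate) phase, CO2/i-PrOH, 15 °C; fractions collected cold, evaporated below 10 °C and stored solid at −20 °C; the other antipode is re-equilibrated to 26 (wet THF, 1% Et3N, rt) and re-injected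
Reagents that add atoms: none
Why: In this chromatographic resolution on a chiral stationary phase, C2 is fixed as R by collecting the antipode whose ECD spectrum matches the curve calculated for (R), confirmed by anomalous-dispersion crystal-structure analysis, and no later step exists that could scramble it.

**Compound list**
1 | 3,5-dimethoxybenzaldehyde | COc1cc(C=O)cc(OC)c1 | starting material
2 | (2-methylpropyl)triphenylphosphonium bromide | CC(C)C[P+](c1ccccc1)(c1ccccc1)c1ccccc1.[Br-] | starting material
3 | (2-methylpropylidene)triphenylphosphorane | CC(C)C=P(c1ccccc1)(c1ccccc1)c1ccccc1 | intermediate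
4 | 1,3-dimethoxy-5-(3-methylbut-1-en-1-yl)benzene (Z/E mixture) | COc1cc(C=CC(C)C)cc(OC)c1 | intermediate
5 | 1,3-dimethoxy-5-(3-methylbutyl)benzene | COc1cc(CCC(C)C)cc(OC)c1 | intermediate
6 | 1,3-bis[(dibromoboryl)oxy]-5-(3-methylbutyl)benzene | CC(C)CCc1cc(OB(Br)Br)cc(OB(Br)Br)c1 | intermediate
7 | 5-(3-methylbutyl)benzene-1,3-diol | CC(C)CCc1cc(O)cc(O)c1 | intermediate
8 | N-{[2,4-dihydroxy-6-(3-methylbutyl)phenyl]methylidene}-N-methylmethanaminium dichlorophosphate | CC(C)CCc1cc(O)cc(O)c1C=[N+](C)C.[O-]P(=O)(Cl)Cl | intermediate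
9 | 2,4-dihydroxy-6-(3-methylbutyl)benzaldehyde | CC(C)CCc1cc(O)cc(O)c1C=O | intermediate
10 | 2,4-bis(benzyloxy)-6-(3-methylbutyl)benzaldehyde | CC(C)CCc1cc(OCc2ccccc2)cc(OCc2ccccc2)c1C=O | intermediate
11 | N-methoxy-N-methylacetamide | CC(=O)N(C)OC | starting material
12 | lithium 1-[methoxy(methyl)amino]ethen-1-olate | [Li+].[O-]C(=C)N(C)OC | intermediate
13 | rac-3-[2,4-bis(benzyloxy)-6-(3-methylbutyl)phenyl]-3-hydroxy-N-methoxy-N-methylpropanamide | CC(C)CCc1cc(OCc2ccccc2)cc(OCc2ccccc2)c1C(O)CC(=O)N(C)OC | intermediate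
14 | rac-3-[2,4-bis(benzyloxy)-6-(3-methylbutyl)phenyl]-3-[(tert-butyldimethylsilyl)oxy]-N-methoxy-N-methylpropanamide | CC(C)CCc1cc(OCc2ccccc2)cc(OCc2ccccc2)c1C(CC(=O)N(C)OC)O[Si](C)(C)C(C)(C)C | intermediate
15 | diisobutylaluminium alkoxide of the hemiaminal formed by hydride addition to 14 | CC(C)CCc1cc(OCc2ccccc2)cc(OCc2ccccc2)c1C(CC(O[Al](CC(C)C)CC(C)C)N(C)OC)O[Si](C)(C)C(C)(C)C | intermediate
16 | rac-3-[2,4-bis(benzyloxy)-6-(3-methylbutyl)phenyl]-3-[(tert-butyldimethylsilyl)oxy]propanal | CC(C)CCc1cc(OCc2ccccc2)cc(OCc2ccccc2)c1C(CC=O)O[Si](C)(C)C(C)(C)C | intermediate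
17 | 4-hydroxy-6-methyl-2H-pyran-2-one (triacetic acid lactone) | Cc1cc(O)cc(=O)o1 | starting material
18 | 4-(benzyloxy)-6-methyl-2H-pyran-2-one | Cc1cc(OCc2ccccc2)cc(=O)o1 | intermediate
19 | lithium 4-(benzyloxy)-6-methylidene-6H-pyran-2-olate | [Li+].[O-]C1=CC(OCc2ccccc2)=CC(=C)O1 | intermediate
20 | 4-(benzyloxy)-6-{4-[2,4-bis(benzyloxy)-6-(3-methylbutyl)phenyl]-4-[(tert-butyldimethylsilyl)oxy]-2-hydroxybutyl}-2H-pyran-2-one (racemic diastereomer mixture) | CC(C)CCc1cc(OCc2ccccc2)cc(OCc2ccccc2)c1C(CC(O)Cc1cc(OCc2ccccc2)cc(=O)o1)O[Si](C)(C)C(C)(C)C | intermediate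
21 | 4-(benzyloxy)-6-{4-[2,4-bis(benzyloxy)-6-(3-methylbutyl)phenyl]-2,4-dihydroxybutyl}-2H-pyran-2-one (racemic diastereomer mixture) | CC(C)CCc1cc(OCc2ccccc2)cc(OCc2ccccc2)c1C(O)CC(O)Cc1cc(OCc2ccccc2)cc(=O)o1 | intermediate
22 | rac-4-(benzyloxy)-6-{4-[2,4-bis(benzyloxy)-6-(3-methylbutyl)phenyl]-4-hydroxy-2-oxobutyl}-2H-pyran-2-one | CC(C)CCc1cc(OCc2ccccc2)cc(OCc2ccccc2)c1C(O)CC(=O)Cc1cc(OCc2ccccc2)cc(=O)o1 | intermediate
23 | rac-4-(benzyloxy)-6-{4-[2,4-bis(benzyloxy)-6-(3-methylbutyl)phenyl]-2-hydroxy-4-oxobutyl}-2H-pyran-2-one | CC(C)CCc1cc(OCc2ccccc2)cc(OCc2ccccc2)c1C(=O)CC(O)Cc1cc(OCc2ccccc2)cc(=O)o1 | intermediate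
24 | 1-[2,4-bis(benzyloxy)-6-(3-methylbutyl)phenyl]-4-[4-(benzyloxy)-2-oxo-2H-pyran-6-yl]butane-1,3-dione | CC(C)CCc1cc(OCc2ccccc2)cc(OCc2ccccc2)c1C(=O)CC(=O)Cc1cc(OCc2ccccc2)cc(=O)o1 | intermediate
25 | 1-[2,4-dihydroxy-6-(3-methylbutyl)phenyl]-4-(4-hydroxy-2-oxo-2H-pyran-6-yl)butane-1,3-dione | CC(C)CCc1cc(O)cc(O)c1C(=O)CC(=O)Cc1cc(O)cc(=O)o1 | intermediate
26 | rac-2,7-dihydroxy-2-[(4-hydroxy-2-oxo-2H-pyran-6-yl)methyl]-5-(3-methylbutyl)-2,3-dihydro-4H-chromen-4-one | CC(C)CCc1cc(O)cc2c1C(=O)CC(O)(Cc1cc(O)cc(=O)o1)O2 | intermediate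
27 | (2R)-2,7-dihydroxy-2-[(4-hydroxy-2-oxo-2H-pyran-6-yl)methyl]-5-(3-methylbutyl)-2,3-dihydro-4H-chromen-4-one | CC(C)CCc1cc(O)cc2c1C(=O)C[C@@](O)(Cc1cc(O)cc(=O)o1)O2 | target

**Total step count:** 14.
**Longest linear sequence:** 13 (steps 1–8 and 10–14; step 9 is the side branch).

**Three steps most likely to fail**

**Step 14.** The antipodes may interconvert through 25 on the column or during evaporation, or may not separate. The fallback sets out from 26 and comes back at 27. It uses the lability instead of fighting it, through a crystallisation-induced diastereomer transformation.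
- 26 is slurried with 1.0 equiv of N,N-dimethyl-1-phenylethylamine (the enantiomer that delivers 27) in i-PrOAc/heptane at 35–40 °C and cooled slowly. The amine is tertiary, so it cannot condense with the diketone or the pyrone.
- The amine deprotonates the acidic pyrone hydroxyl (pKa about 5) and also catalyses ring–chain epimerisation in solution. The whole batch therefore drains into the less soluble salt, N,N-dimethyl-1-phenylethylammonium 6-{[(2R)-2,7-dihydroxy-5-(3-methylbutyl)-4-oxo-3,4-dihydro-2H-chromen-2-yl]methyl}-2-oxo-2H-pyran-4-olate F2.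
- Which amine antipode pairs with the (R)-hemiketal is settled in a small screen, since both are sold.
- Partition of the salt between cold EtOAc and cold aqueous citric acid at 0 °C frees 27.

**Step 13.** The pyrone C5–C6 double bond may be reduced before the third benzyl group has left, or the product may dehydrate to the chromone on the catalyst. The fallback sets out from 24 and comes back at 26. It replaces reduction by Lewis-acid benzyl transfer.
- BCl3 (6 equiv) and pentamethylbenzene (9 equiv) in CH2Cl2 at −78 °C pass the benzyl cations to the arene scavenger without touching any C=C bond.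
- A cold quench with aqueous NaH2PO4/THF gives 25, which closes to 26.
- New compounds on this way: none F0.

**Step 12.** Oxidising two carbinols in one pot risks dehydration of 22 or 23, incomplete oxidation of the hindered benzylic alcohol, or over-oxidation of the active methylenes. The fallback sets out from 20 and comes back at 24. The two oxidations are separated by using the silyl group as a differentiator.
- Dess–Martin periodinane/NaHCO3 in CH2Cl2 at 0 °C oxidises the only free hydroxyl of 20 to rac-4-(benzyloxy)-6-{4-[2,4-bis(benzyloxy)-6-(3-methylbutyl)phenyl]-4-[(tert-butyldimethylsilyl)oxy]-2-oxobutyl}-2H-pyran-2-one F1.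
- Et3N·3HF in MeCN at rt is nearly neutral, so it causes neither β-elimination nor benzylic ionisation. It removes the silyl group to give 22, which is now isolated.
- A single IBX oxidation (EtOAc, 75 °C) of this β-hydroxy ketone gives 24.

**Further compounds**
F1 | step 12 | rac-4-(benzyloxy)-6-{4-[2,4-bis(benzyloxy)-6-(3-methylbutyl)phenyl]-4-[(tert-butyldimethylsilyl)oxy]-2-oxobutyl}-2H-pyran-2-one | CC(C)CCc1cc(OCc2ccccc2)cc(OCc2ccccc2)c1C(CC(=O)Cc1cc(OCc2ccccc2)cc(=O)o1)O[Si](C)(C)C(C)(C)C
F0 | step 13 | none | none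
F2 | step 14 | N,N-dimethyl-1-phenylethylammonium 6-{[(2R)-2,7-dihydroxy-5-(3-methylbutyl)-4-oxo-3,4-dihydro-2H-chromen-2-yl]methyl}-2-oxo-2H-pyran-4-olate (configuration of the amine not encoded in the SMILES) | CC(C)CCc1cc(O)cc2c1C(=O)C[C@@](O)(Cc1cc([O-])cc(=O)o1)O2.CC([NH+](C)C)c1ccccc1
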